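The C5–C10 bond of ring A (C1–C5, C10) is the disconnection on which the route rests. C10 lies between the oxygenated carbons C1 and C20, so it is the α-carbon of a latent β-keto ester; C5 carries the oxygenated C6, a latent alkyne terminus. One Conia-ene cycloisomerization of the acyclic alkynyl β-keto ester 8 (tert-butyl 6,6-dimethyl-3-oxooct-7-ynoate) joins C10 to C5 next to the gem-dimethyl carbon C4. It delivers the C1 ketone, the C20 ester and the C5=C6 methylidene together. An asymmetric Michael addition then fixes C10, and a samarium diiodide dialdehyde cascade later builds rings C and D on the spirolactone.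

Key step: step 4

Remark: atoms are labelled as in ent-kaurane. Ring A = C1–C5/C10; C6 = CH2OAc carbon on C5; C20 = lactone CH2 on C10; C7 = lactone C=O; ring C = C8, C9, C11–C14; ring D = C8, C14, C13, C16, C15; C17 = methylidene.
Assumption: the quinine-derived catalyst of step 5 is taken to give the (R)-configured C10; its quinidine-derived pseudo-enantiomer is used if the opposite sense is found.

Step 1
Reactants: 1 isobutyraldehyde; 2 methyl acrylate
Product: 5 methyl 4,4-dimethyl-5-oxopentanoate, via enamine 3 (not isolated), via aminocyclobutane adduct 4 (not isolated)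
Conditions: pyrrolidine (1.05 equiv), 4 Å MS, 0 °C to rt; 2, MeCN, reflux; then AcOH/H2O, 60 °C
Reagents that add atoms: water, O
Why: Stork enamine Michael addition: the pyrrolidine enamine of isobutyraldehyde adds to the acrylate (through its [2+2] adduct) and aqueous acid releases the δ-oxo ester, building the quaternary carbon C4 without any stereocenter.

Step 2
Reactants: 5 methyl 4,4-dimethyl-5-oxopentanoate
Product: 6 methyl 4,4-dimethylhex-5-ynoate
Conditions: dimethyl (1-diazo-2-oxopropyl)phosphonate, K2CO3, MeOH, 0 °C to rt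
Reagents that add atoms: dimethyl (1-diazo-2-oxopropyl)phosphonate, CC(=O)C(=[N+]=[N-])P(=O)(OC)OC
Why: Seyferth–Gilbert homologation (Ohira–Bestmann variant) turns the non-enolizable aldehyde into the terminal alkyne C5≡C6 and leaves the methyl ester intact.

Step 3
Reactants: 6 methyl 4,4-dimethylhex-5-ynoate; 7 tert-butyl acetate
Product: 8 tert-butyl 6,6-dimethyl-3-oxooct-7-ynoate
Conditions: LDA (3.2 equiv), 7 (3.0 equiv), THF, −78 °C; then 6, −78 to −30 °C; 1 M HCl
Reagents that add atoms: none
Why: Crossed Claisen condensation: the excess lithium enolate of tert-butyl acetate acylates on the methyl ester and the β-keto ester is held as its enolate until work-up, the surplus base also covering the acidic alkyne C–H.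

Step 4
Reactants: 8 tert-butyl 6,6-dimethyl-3-oxooct-7-ynoate
Product: 9 tert-butyl 3,3-dimethyl-2-methylidene-6-oxocyclohexane-1-carboxylate
Conditions: [JohnPhosAu(MeCN)]SbF6 (3 mol%), CH2Cl2, 25 °C
Reagents that add atoms: none
Why: Conia-ene cycloisomerization: the cationic gold(I) complex π-activates the alkyne, the enol carbon C10 of the β-keto ester attacks the internal alkyne carbon C5 anti to gold, and protodeauration of the vinyl-gold species releases the exocyclic C5=C6 methylidene and the catalyst. The closest known reaction is the metal-catalysed Conia-ene cyclization of ε-alkynyl β-keto esters in which the ketone lies inside the new ring. Ring A closes in the 6-(enolendo)-exo-dig mode, because attack at the terminal carbon C6 would need a seven-membered anti-Markovnikov closure. No permanent stereocenter is created: C5 is sp2 and C10 remains a tautomerizable β-keto ester methine that is fixed in step 5. The step needs C- over O-cyclization, exo over endo closure, and no isomerization to the conjugated enone. The chelated β-keto ester enol reacts at carbon, the gem-dimethyl group at C4 (Thorpe–Ingold effect) brings C10 and C5 together, and neutral aprotic conditions keep the product as its hydrogen-bonded enol.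

Step 5
Reactants: 9 tert-butyl 3,3-dimethyl-2-methylidene-6-oxocyclohexane-1-carboxylate; 10 acrolein
Product: 11 tert-butyl (1R)-3,3-dimethyl-2-methylidene-6-oxo-1-(3-oxopropyl)cyclohexane-1-carboxylate
Conditions: 10 (3 equiv), 9-O-(9-phenanthryl)cupreine (6′-OH quinine-derived catalyst, 10 mol%), CH2Cl2, −24 °C
Reagents that add atoms: none
Why: Bifunctional cinchona-alkaloid-catalysed Michael addition of a cyclic β-keto ester to acrolein: the quinuclidine-bound enol is alkylated at C10 while the 6′-OH activates acrolein, so the catalyst sets the quaternary stereocenter C10 and attaches C9–C8–C7.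

Step 6
Reactants: 11 Michael adduct
Product: 13 triol ester (tert-butyl ester with 1-OH; 6-OH; 7-OH), via organoborane 12 (not isolated)
Conditions: BH3·THF (4 equiv), THF, −20 °C to rt; then aq. NaOH, 30% H2O2, 0 °C; neutral work-up
Reagents that add atoms: hydrogen peroxide, OO
Why: Borane reduces the aldehyde and the C1 ketone and hydroborates the C5=C6 methylidene (oxidative work-up): hydride reaches C1 axially, anti to the axial ester on C10 (Felkin–Anh, polar group anti), giving the equatorial C1–OH cis to C20, and H–B adds to C5=C6 from the face anti to the axial ester and the axial C4 methyl, placing C6 equatorial and cis to C20.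

Step 7
Reactants: 13 triol ester
Product: 14 C7 pivalate
Conditions: PivCl (1.05 equiv), pyridine, CH2Cl2, −20 °C
Reagents that add atoms: pivaloyl chloride, CC(C)(C)C(Cl)=O
Why: Selective acylation: pivaloyl chloride discriminates the unhindered primary C7–OH from the primary C6–OH flanked by two quaternary carbons and from the secondary C1–OH.

Step 8
Reactants: 14 C7 pivalate
Product: 15 bis-TBS ether
Conditions: TBSOTf (2.5 equiv), 2,6-lutidine, CH2Cl2, 0 °C
Reagents that add atoms: tert-butyldimethylsilyl triflate, CC(C)(C)[Si](C)(C)OS(=O)(=O)C(F)(F)F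
Why: Silyl triflate silylation protects the C1 and C6 hydroxyls as base-stable TBS ethers for the later enolate steps and blocks C1–O from forming a competing 1,7-lactone.

Step 9
Reactants: 15 bis-TBS ether
Product: 16 C7/C20 diol
Conditions: LiAlH4, THF, 0 to 40 °C; Fieser work-up
Reagents that add atoms: none
Why: Lithium aluminium hydride reduces the tert-butyl ester to the C20 carbinol and cleaves the pivalate in the same operation, while the TBS ethers and the three stereocenters are untouched.

Step 10
Reactants: 16 C7/C20 diol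
Product: 18 bis-TBS spirolactone, via lactol 17 (not isolated)
Conditions: TEMPO (20 mol%), PhI(OAc)2 (2.5 equiv), CH2Cl2, rt
Reagents that add atoms: none
Why: Nitroxyl-catalysed oxidative lactonization of a 1,5-diol: the unhindered C7–OH is oxidized in preference to the neopentyl C20–OH, the aldehyde closes with C20–OH to the six-membered lactol, and this is oxidized on to the spiro δ-lactone.

Step 11
Reactants: 19 (cyclopent-3-en-1-yl)methanol
Product: 20 4-(iodomethyl)cyclopentene
Conditions: I2, PPh3, imidazole, CH2Cl2, 0 °C to rt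
Reagents that add atoms: iodine, II
Why: Appel-type iodination converts the primary alcohol into the iodide by SN2 without touching the ring alkene.

Step 12
Reactants: 18 bis-TBS spirolactone; 20 4-(iodomethyl)cyclopentene
Product: 21 C8-alkylated spirolactone
Conditions: LDA (1.1 equiv), THF, −78 °C; then 20, DMPU, −78 to −20 °C; sat. aq. NH4Cl
Reagents that add atoms: none
Why: Lactone enolate alkylation: the lithium enolate at C8 is alkylated by the primary iodide, and the C8 configuration is irrelevant because C8 becomes sp2 in the next step.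

Step 13
Reactants: 21 C8-alkylated spirolactone
Product: 23 unsaturated spirolactone (C8=C9), via selenide 22 (not isolated)
Conditions: LDA (1.2 equiv), THF, −78 °C; PhSeBr; then 30% H2O2, pyridine, CH2Cl2, 0 °C to rt
Reagents that add atoms: none
Why: α-Selenenylation of the lactone enolate and selenoxide syn-elimination toward C9 should give the conjugated endocyclic C8=C9 lactone, the pyridine-buffered peroxide sparing the cyclopentene.

Step 14
Reactants: 23 unsaturated spirolactone
Product: 25 diacetate, via diol 24 (not isolated)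
Conditions: HF·pyridine, pyridine/THF, 0 °C to rt; then Ac2O, DMAP, pyridine, rt
Reagents that add atoms: acetic anhydride, CC(=O)OC(C)=O
Why: Fluoride-mediated desilylation followed by DMAP-catalysed acetylation installs the C1 and C6 acetates of the target once no strongly basic step remains.

Step 15
Reactants: 25 diacetate
Product: 27 dialdehyde, via ozonide 26 (not isolated)
Conditions: O3, CH2Cl2, −78 °C (Sudan Red 7B end point); then PPh3, −78 °C to rt
Reagents that add atoms: ozone, [O-][O+]=O
Why: Ozonolysis with reductive work-up cleaves the electron-rich cyclopentene, which reacts far faster than the electron-poor trisubstituted lactone alkene, and unveils two identical CH2CHO arms on the still prochiral C13.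

Step 16
Reactants: 27 dialdehyde
Product: 29 tetracyclic 11,15-diol, via samarium enolate 28 (not isolated)
Conditions: SmI2 (2.5 equiv, 0.1 M in THF, added over 1 h), LiBr, THF, −78 °C; then sat. aq. NH4Cl
Reagents that add atoms: none
Why: Ketyl–olefin cyclization/aldol cascade: the ketyl of one arm adds 6-endo to C9 of the unsaturated lactone from the face flanked by the C1 acetoxy group (anti to the bulkier C5 acetoxymethyl side) through a chair transition state with O–Sm and the second arm equatorial (setting C9, C11 and C13), and the Sm(III) enolate then closes ring D by aldol addition to the second aldehyde anti to the new C9–C11 bond (setting C8 and, by chelation, the exo C15–OH).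

Step 17
Reactants: 29 tetracyclic 11,15-diol
Product: 30 15-ketone
Conditions: Dess–Martin periodinane (1.1 equiv), pyridine, CH2Cl2, 0 °C
Reagents that add atoms: none
Why: Chemoselective Dess–Martin oxidation: ligand exchange at iodine should occur at the exposed exo C15–OH and not at the axial C11–OH buried under the C15–C16 bridge, so only the C15 carbinol becomes the β-keto lactone ketone.

Step 18
Reactants: 30 15-ketone
Product: 32 Rabdosin B, via Mannich base 31 (not isolated)
Conditions: paraformaldehyde (5 equiv), N-methylanilinium trifluoroacetate (2 equiv), THF, reflux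
Reagents that add atoms: paraformaldehyde (as formaldehyde), C=O
Why: Mannich condensation and amine elimination (α-methylenation) take place at C16, the only enolizable position of the C15 ketone, and the mildly acidic medium leaves the acetates, the lactone and the free 11-OH untouched.

Compound list
1 | isobutyraldehyde | CC(C)C=O | starting material
2 | methyl acrylate | C=CC(=O)OC | starting material
3 | 1-(2-methylprop-1-en-1-yl)pyrrolidine | CC(C)=CN1CCCC1 | intermediate
4 | methyl 3,3-dimethyl-2-(pyrrolidin-1-yl)cyclobutane-1-carboxylate (diastereomer mixture) | COC(=O)C1CC(C)(C)C1N1CCCC1 | intermediate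
5 | methyl 4,4-dimethyl-5-oxopentanoate | COC(=O)CCC(C)(C)C=O | intermediate
6 | methyl 4,4-dimethylhex-5-ynoate | COC(=O)CCC(C)(C)C#C | intermediate
7 | tert-butyl acetate | CC(=O)OC(C)(C)C | starting material
8 | tert-butyl 6,6-dimethyl-3-oxooct-7-ynoate | CC(C)(C)OC(=O)CC(=O)CCC(C)(C)C#C | intermediate
9 | tert-butyl 3,3-dimethyl-2-methylidene-6-oxocyclohexane-1-carboxylate (racemic, keto/enol tautomers; ring A with C1 ketone, C20 ester on C10, C5=C6) | C=C1C(C(=O)OC(C)(C)C)C(=O)CCC1(C)C | intermediate
10 | acrolein | C=CC=O | starting material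
11 | tert-butyl (1R)-3,3-dimethyl-2-methylidene-6-oxo-1-(3-oxopropyl)cyclohexane-1-carboxylate (C10 quaternary, configured as in the target) | O=CCC[C@]1(C(=O)OC(C)(C)C)C(=O)CCC(C)(C)C1=C | intermediate
12 | organoborane from 11 (shown with BH2 units: C6-borane, O-boryl groups at C1 and C7) | BOCCC[C@]1(C(=O)OC(C)(C)C)[C@@H](OB)CCC(C)(C)[C@H]1CB | intermediate
13 | tert-butyl 6-hydroxy-2-(hydroxymethyl)-1-(3-hydroxypropyl)-3,3-dimethylcyclohexane-1-carboxylate (1-OH and C6H2OH both cis to the C20 ester; C1, C5, C10 as in the target) | OCCC[C@]1(C(=O)OC(C)(C)C)[C@@H](O)CCC(C)(C)[C@H]1CO | intermediate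
14 | C7-O-pivalate of 13 | CC(C)(C)C(=O)OCCC[C@]1(C(=O)OC(C)(C)C)[C@@H](O)CCC(C)(C)[C@H]1CO | intermediate
15 | C1,C6-bis-O-TBS ether of 14 | CC(C)(C)C(=O)OCCC[C@]1(C(=O)OC(C)(C)C)[C@@H](O[Si](C)(C)C(C)(C)C)CCC(C)(C)[C@H]1CO[Si](C)(C)C(C)(C)C | intermediate
16 | C7/C20 diol: 3-[1-(hydroxymethyl)cyclohexyl]propan-1-ol with 2-OTBS, 6-CH2OTBS and 5,5-dimethyl on the ring (ring A as in the target) | OCCC[C@]1(CO)[C@@H](O[Si](C)(C)C(C)(C)C)CCC(C)(C)[C@H]1CO[Si](C)(C)C(C)(C)C | intermediate
17 | spiro lactol (C7 hemiacetal with C20–O; anomer mixture) | OC1CC[C@]2(CO1)[C@@H](O[Si](C)(C)C(C)(C)C)CCC(C)(C)[C@H]2CO[Si](C)(C)C(C)(C)C | intermediate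
18 | bis-TBS spirolactone: 2-oxaspiro[5.5]undecan-3-one with C1–OTBS, C6H2–OTBS, 4,4-dimethyl (kaurane labels; C1–O, C6 and C20 mutually cis) | O=C1CC[C@]2(CO1)[C@@H](O[Si](C)(C)C(C)(C)C)CCC(C)(C)[C@H]2CO[Si](C)(C)C(C)(C)C | intermediate
19 | (cyclopent-3-en-1-yl)methanol | OCC1CC=CC1 | starting material
20 | 4-(iodomethyl)cyclopentene | ICC1CC=CC1 | intermediate
21 | 18 carrying a (cyclopent-3-en-1-yl)methyl group at C8 (C8 epimer mixture) | O=C1C(CC3CC=CC3)C[C@]2(CO1)[C@@H](O[Si](C)(C)C(C)(C)C)CCC(C)(C)[C@H]2CO[Si](C)(C)C(C)(C)C | intermediate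
22 | C8-phenylselanyl derivative of 21 (C8 epimer mixture) | O=C1C(CC3CC=CC3)([Se]c3ccccc3)C[C@]2(CO1)[C@@H](O[Si](C)(C)C(C)(C)C)CCC(C)(C)[C@H]2CO[Si](C)(C)C(C)(C)C | intermediate
23 | α,β-unsaturated spirolactone (C8=C9), bis-TBS | O=C1C(CC3CC=CC3)=C[C@]2(CO1)[C@@H](O[Si](C)(C)C(C)(C)C)CCC(C)(C)[C@H]2CO[Si](C)(C)C(C)(C)C | intermediate
24 | α,β-unsaturated spirolactone, C1/C6 diol | O=C1C(CC3CC=CC3)=C[C@]2(CO1)[C@@H](O)CCC(C)(C)[C@H]2CO | intermediate
25 | α,β-unsaturated spirolactone, C1/C6 diacetate | O=C1C(CC3CC=CC3)=C[C@]2(CO1)[C@@H](OC(C)=O)CCC(C)(C)[C@H]2COC(C)=O | intermediate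
26 | secondary ozonide of 25 (1,2,4-trioxolane across the former cyclopentene C=C) | O=C1C(CC3CC4OOC(C3)O4)=C[C@]2(CO1)[C@@H](OC(C)=O)CCC(C)(C)[C@H]2COC(C)=O | intermediate
27 | dialdehyde: 25 with the C8 substituent CH2CH(CH2CHO)2 | O=C1C(CC(CC=O)CC=O)=C[C@]2(CO1)[C@@H](OC(C)=O)CCC(C)(C)[C@H]2COC(C)=O | intermediate
28 | ring-C samarium(III) enolate (C9–C11 bond formed; C11–OSmI2; C7(OSmI2)=C8; free CH2CHO arm on C13) | O=CC[C@@H]1C[C@H](O[Sm](I)I)[C@H]2[C@]3(COC(O[Sm](I)I)=C2C1)[C@@H](OC(C)=O)CCC(C)(C)[C@H]3COC(C)=O | intermediate
29 | tetracyclic diol: 16-nor-17-deoxo skeleton of the target with 11-OH (as in the target) and exo 15-OH; C16 = CH2 | C1[C@H](O)[C@]23C[C@H]1C[C@H](O)[C@H]2[C@]1(COC3=O)[C@@H](OC(C)=O)CCC(C)(C)[C@H]1COC(C)=O | intermediate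
30 | 15-ketone (Rabdosin B lacking the C17 methylidene) | C1C(=O)[C@]23C[C@H]1C[C@H](O)[C@H]2[C@]1(COC3=O)[C@@H](OC(C)=O)CCC(C)(C)[C@H]1COC(C)=O | intermediate
31 | Mannich base: 30 with CH2N(CH3)Ph at C16 (C16 epimer mixture) | CN(CC1C(=O)[C@]23C[C@H]1C[C@H](O)[C@H]2[C@]1(COC3=O)[C@@H](OC(C)=O)CCC(C)(C)[C@H]1COC(C)=O)c1ccccc1 | intermediate
32 | Rabdosin B | C=C1C(=O)[C@]23C[C@H]1C[C@H](O)[C@H]2[C@]1(COC3=O)[C@@H](OC(C)=O)CCC(C)(C)[C@H]1COC(C)=O | target

Total step count: 18. Longest linear sequence: 17 (steps 1–10 and 12–18; step 11 is a one-step side branch).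

Steps most likely to fail

Step 16. The two aldehyde arms may undergo pinacol coupling with each other before the ketyl finds C9, or the ketyl may add to the wrong face of the lactone. The fallback uses polar umpolung, in which the competing arm–arm reaction (benzoin) is reversible. It sets out from dialdehyde 27: an N-mesityl triazolium carbene catalyst with DBU effects a Stetter addition of one arm to C9, and the lactone enolate then adds to the second aldehyde, giving the 11-keto-15-hydroxy tetracycle F5. NaBH4 in MeOH at −40 °C should deliver hydride to C11 from the exo face, away from the C15–C16 bridge, and the route is rejoined at diol 29.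

Step 17. Chemoselectivity between the two secondary carbinols may be lost, with oxidation of the C11–OH or of both. The fallback differentiates them by protection and sets out from diol 29. TESOTf/2,6-lutidine gives the bis-TES ether F6. PPTS in MeOH cleaves only the exposed exo C15 silyl ether, giving the 11-O-TES 15-alcohol F7. Dess–Martin oxidation gives the 11-O-TES 15-ketone F8, and HF·pyridine removes the hindered TES group, returning to ketone 30.

Step 5. The catalytic Michael addition may give low enantioselectivity, or the extended enol may be attacked at C6 instead of C10. The fallback uses a stoichiometric chiral enamine and sets out from 9. Condensation with (S)-1-phenylethylamine (TsOH, toluene, water removal) gives the chiral enamino ester F1; the enantiomeric amine is used if the opposite face is attacked. Aza-ene-type Michael addition to methyl acrylate anti to the phenyl group, then aqueous acetic acid hydrolysis, gives the keto diester F2. Borane reduction/hydroboration and oxidative work-up give the diol diester F3. TBSOTf gives the bis-TBS diester F4, and LiAlH4 reduces both esters, rejoining the route at diol 16 (the pivalate step is then not needed).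

Further compounds
F1 | step 5 | tert-butyl 3,3-dimethyl-2-methylidene-6-{[(1S)-1-phenylethyl]amino}cyclohex-6-ene-1-carboxylate (enamino ester of 9; C1=C10 double bond) | C=C1C(C(=O)OC(C)(C)C)=C(N[C@@H](C)c2ccccc2)CCC1(C)C
F2 | step 5 | tert-butyl (1R)-1-(3-methoxy-3-oxopropyl)-3,3-dimethyl-2-methylidene-6-oxocyclohexane-1-carboxylate | COC(=O)CC[C@]1(C(=O)OC(C)(C)C)C(=O)CCC(C)(C)C1=C
F3 | step 5 | diol diester: F2 with C1–OH and C6H2OH (both cis to the C20 ester) | COC(=O)CC[C@]1(C(=O)OC(C)(C)C)[C@@H](O)CCC(C)(C)[C@H]1CO
F4 | step 5 | C1,C6-bis-O-TBS ether of F3 | COC(=O)CC[C@]1(C(=O)OC(C)(C)C)[C@@H](O[Si](C)(C)C(C)(C)C)CCC(C)(C)[C@H]1CO[Si](C)(C)C(C)(C)C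
F5 | step 16 | 11-keto-15-hydroxy tetracycle (Stetter–aldol product) | C1[C@H](O)[C@]23C[C@H]1CC(=O)[C@H]2[C@]1(COC3=O)[C@@H](OC(C)=O)CCC(C)(C)[C@H]1COC(C)=O
F6 | step 17 | 11,15-bis-O-triethylsilyl ether of 29 | C1[C@H](O[Si](CC)(CC)CC)[C@]23C[C@H]1C[C@H](O[Si](CC)(CC)CC)[C@H]2[C@]1(COC3=O)[C@@H](OC(C)=O)CCC(C)(C)[C@H]1COC(C)=O
F7 | step 17 | 11-O-triethylsilyl ether of 29 (15-OH free) | C1[C@H](O)[C@]23C[C@H]1C[C@H](O[Si](CC)(CC)CC)[C@H]2[C@]1(COC3=O)[C@@H](OC(C)=O)CCC(C)(C)[C@H]1COC(C)=O
F8 | step 17 | 11-O-triethylsilyl ether of 15-ketone 30 | C1C(=O)[C@]23C[C@H]1C[C@H](O[Si](CC)(CC)CC)[C@H]2[C@]1(COC3=O)[C@@H](OC(C)=O)CCC(C)(C)[C@H]1COC(C)=O
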